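The 1,2-dioxane (O1, O2, C3 bearing the propanoate arm, C4, C5, C6 bearing the phenyloctyl arm) is cut across C5–C6 and O2–C3. What remains is a C6–O1–O2 unit, read as the peroxycarbenium ion of 10-phenyldecan-2-one, and a C3–C4–C5 unit whose quaternary C3 and two CH2 groups are the ring of a 1,1-disubstituted cyclopropane. A chiral-anion-controlled, strain-releasing formal [3+3] annulation of a silyl peroxyketal with that cyclopropane forms the C–C bond, the O–C bond, the ring and both fully substituted peroxy carbons in one operation. Its precursors are an acyclic peroxyketal and methyl 3-(1-methylcyclopropyl)propanoate; ester hydrolysis finishes.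

Key step: step 6

The catalyst enantiomer in step 6 is chosen to lead to the (3R,6S) series; a pilot run shows which one does so.

Step 1
Reactants: 1 (8-bromooctyl)benzene; 2 isopropenylmagnesium bromide (prop-1-en-2-ylmagnesium bromide, THF solution)
Product: 3 2-methyl-10-phenyldec-1-ene
Conditions: Fe(acac)3 (5 mol%), TMEDA, hexamethylenetetramine, THF, 0 °C, slow addition of 2
Reagents that add atoms: none
Why: Iron-catalysed Kumada-type cross-coupling of a primary alkyl bromide with an alkenyl Grignard reagent is fast at 0 °C and should outrun β-hydride elimination under amine ligation; no stereocentre is formed.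

Step 2
Reactants: 3 2-methyl-10-phenyldec-1-ene
Product: 6 2-hydroperoxy-2-methoxy-10-phenyldecane (racemic), via primary ozonide 4 (not isolated), via carbonyl oxide 5 (not isolated)
Conditions: O3, CH2Cl2/MeOH (4:1), −78 °C; N2 purge; cold aqueous work-up without reductant
Reagents that add atoms: ozone, [O-][O+]=O; methanol, CO
Why: Ozonolysis in methanol (Criegee mechanism): primary ozonide 4 should cyclorevert mainly to formaldehyde and the more substituted, alkyl-stabilised carbonyl oxide 5, which methanol traps as the α-methoxy hydroperoxide; the new ketal centre is racemic and is erased again in step 6.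

Step 3
Reactants: 6 2-hydroperoxy-2-methoxy-10-phenyldecane
Product: 7 triethyl[(2-methoxy-10-phenyldecan-2-yl)peroxy]silane (racemic)
Conditions: Et3SiCl, imidazole, DMAP (cat.), CH2Cl2, 0 °C
Reagents that add atoms: chlorotriethylsilane, CC[Si](Cl)(CC)CC
Why: O-Silylation of the acidic hydroperoxide oxygen under mild base leaves the ketal untouched and gives a silyl peroxyketal, the established precursor type of peroxycarbenium ions; no stereocentre is touched.

Step 4
Reactants: 8 2-methylprop-2-en-1-ol; 9 trimethyl orthoacetate
Product: 12 methyl 4-methylpent-4-enoate, via mixed orthoester 10 (not isolated), via ketene acetal 11 (not isolated)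
Conditions: EtCO2H (cat.), neat in excess 9, 110 → 140 °C, MeOH distilled off
Reagents that add atoms: none
Why: Johnson–Claisen rearrangement: acid-catalysed exchange gives mixed orthoester 10, loss of methanol gives ketene acetal 11, and the [3,3]-sigmatropic shift delivers the γ,δ-unsaturated ester; no stereocentre is formed.

Step 5
Reactants: 12 methyl 4-methylpent-4-enoate
Product: 13 methyl 3-(1-methylcyclopropyl)propanoate
Conditions: Et2Zn, CH2I2, CH2Cl2, 0 °C → rt
Reagents that add atoms: diiodomethane, ICI
Why: Furukawa–Simmons–Smith cyclopropanation: the zinc carbenoid transfers CH2 to the electron-rich 1,1-disubstituted alkene while the ester is inert; the product is achiral, its two ring CH2 groups being enantiotopic.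

Step 6
Reactants: 7 triethyl[(2-methoxy-10-phenyldecan-2-yl)peroxy]silane; 13 methyl 3-(1-methylcyclopropyl)propanoate (1.5 equiv)
Product: 17 methyl 3-[(3R,6S)-3,6-dimethyl-6-(8-phenyloctyl)-1,2-dioxan-3-yl]propanoate, via peroxycarbenium ion 14 (not isolated), via tertiary carbenium ion 15 (not isolated), via silylperoxonium ion 16 (not isolated)
Conditions: imidodiphosphorimidate (IDPi) Brønsted acid with 3,3′-diaryl-BINOL backbones and N-SO2CF3 core (5 mol%, the antipode that furnishes (3R,6S)-17), CH2Cl2, −60 → −30 °C
Reagents that add atoms: none
Why: Proposed new method: the acid, silylated in the flask, should abstract methoxide from 7 to give peroxycarbenium ion 14 as a contact ion pair with the confined chiral anion; one of the two enantiotopic ring CH2 groups of 13 then attacks the carbenium carbon at its corner (C5–C6 bond, release of about 27 kcal/mol of ring strain), the cyclopropane opens in the Markovnikov sense to tertiary cation 15, and the silylperoxy oxygen collapses onto that cation (O2–C3 bond, ion 16) before the silyl group passes to methoxide and turns the catalyst over. The closest known reaction types are the Lewis-acid [3+2] annulation of silyl peroxyketals with alkenes to 1,2-dioxolanes, the corner-electrophilic opening of alkylcyclopropanes, and silylium-based counter-anion-directed additions to oxocarbenium ions derived from methyl alkyl ketones. The 1,2-dioxane closes by a six-membered, chair-like oxygen-to-carbenium recombination (6-endo with respect to the opened C3–C5 σ-bond), so the whole is a stepwise formal [3+3] annulation. C6 is set in the C–C bond formation by the chiral anion, which must tell the methyl from the long alkyl flank of 14; C3 is set in the ring closure, where the cation is born with C5 on one face and should be captured inside the same ion pair before it relaxes, so both centres trace back to the one catalyst-controlled choice of ring CH2 and carbenium face. The step needs regioselectivity for attack at ring CH2, which the 1,1-disubstitution secures, and chemoselectivity for the σ-bond over the ester carbonyl, which the non-nucleophilic counter-anion secures because carbonyl capture of 15 gives only a reversible dialkoxycarbenium ion.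

Step 7
Reactants: 17 methyl 3-[(3R,6S)-3,6-dimethyl-6-(8-phenyloctyl)-1,2-dioxan-3-yl]propanoate
Product: 18 3-[(3R,6S)-3,6-dimethyl-6-(8-phenyloctyl)-1,2-dioxan-3-yl]propanoic acid
Conditions: LiOH·H2O, THF/MeOH/H2O, 0 °C → rt; then 1 M HCl to pH 3 at 0 °C
Reagents that add atoms: lithium hydroxide, [Li+].[OH-]
Why: Saponification of the methyl ester; the di-tertiary dialkyl peroxide has no α-hydrogen (no Kornblum–DeLaMare fragmentation) and both stereocentres are quaternary, so neither the O–O bond nor the configuration should be at risk.

Compound list
1 | (8-bromooctyl)benzene | BrCCCCCCCCc1ccccc1 | starting material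
2 | isopropenylmagnesium bromide | CC(=C)[Mg]Br | starting material
3 | 2-methyl-10-phenyldec-1-ene | CC(=C)CCCCCCCCc1ccccc1 | intermediate
4 | primary ozonide, 4-methyl-4-(8-phenyloctyl)-1,2,3-trioxolane | CC1(CCCCCCCCc2ccccc2)COOO1 | intermediate (not isolated)
5 | carbonyl oxide of 10-phenyldecan-2-one | CC(CCCCCCCCc1ccccc1)=[O+][O-] | intermediate (not isolated)
6 | 2-hydroperoxy-2-methoxy-10-phenyldecane (racemic) | COC(C)(CCCCCCCCc1ccccc1)OO | intermediate
7 | triethyl[(2-methoxy-10-phenyldecan-2-yl)peroxy]silane (racemic) | CC[Si](CC)(CC)OOC(C)(OC)CCCCCCCCc1ccccc1 | intermediate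
8 | 2-methylprop-2-en-1-ol | CC(=C)CO | starting material
9 | trimethyl orthoacetate | CC(OC)(OC)OC | starting material
10 | mixed orthoester, 1,1-dimethoxy-1-(2-methylprop-2-enyloxy)ethane | CC(OC)(OC)OCC(C)=C | intermediate (not isolated)
11 | ketene acetal, 1-methoxy-1-(2-methylprop-2-enyloxy)ethene | C=C(OC)OCC(C)=C | intermediate (not isolated)
12 | methyl 4-methylpent-4-enoate | COC(=O)CCC(C)=C | intermediate
13 | methyl 3-(1-methylcyclopropyl)propanoate | COC(=O)CCC1(C)CC1 | intermediate
14 | peroxycarbenium ion, (10-phenyldecan-2-ylidene)(triethylsilyloxy)oxonium, paired with the catalyst anion | CC(CCCCCCCCc1ccccc1)=[O+]O[Si](CC)(CC)CC | intermediate (not isolated)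
15 | tertiary carbenium ion, methyl (7S)-4,7-dimethyl-15-phenyl-7-[(triethylsilyl)peroxy]pentadecanoate with the cationic centre at C4 | C[C@](CCCCCCCCc1ccccc1)(CC[C+](C)CCC(=O)OC)OO[Si](CC)(CC)CC | intermediate (not isolated)
16 | silylperoxonium ion, 17 carrying triethylsilyl on O2 | C[C@]1(CCCCCCCCc2ccccc2)CC[C@](C)(CCC(=O)OC)[O+]([Si](CC)(CC)CC)O1 | intermediate (not isolated)
17 | methyl 3-[(3R,6S)-3,6-dimethyl-6-(8-phenyloctyl)-1,2-dioxan-3-yl]propanoate | C[C@]1(CCCCCCCCc2ccccc2)CC[C@](C)(CCC(=O)OC)OO1 | intermediate
18 | 3-[(3R,6S)-3,6-dimethyl-6-(8-phenyloctyl)-1,2-dioxan-3-yl]propanoic acid | C[C@]1(CCCCCCCCc2ccccc2)CC[C@](C)(CCC(=O)O)OO1 | target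

Total step count: 7. Longest linear sequence: 5 steps (steps 1, 2, 3, 6, 7).

Steps most likely to fail

Step 6 (proposed new method). The cyclopropane σ-bond may be too weak a nucleophile, so that the peroxycarbenium ion decays first by Criegee/Hock-type migration or by elimination. Cation 15 may lose a proton and re-close under acid without control, or be trapped by the ester carbonyl followed by demethylation to a lactone. Facial discrimination at C6 and at C3 may be poor, which would give the cis diastereomer or low enantiomeric purity. The fallback uses known chemistry only and sets out from 7 and 12. Lewis-acid allyl transfer of the Hosomi–Sakurai type (allyltributylstannane, Me3SiOTf, CH2Cl2, −78 °C) to the peroxycarbenium ion from 7 should give triethyl[(4-methyl-12-phenyldodec-1-en-4-yl)peroxy]silane F1. Cross-metathesis with an excess of 12 (second-generation Grubbs catalyst, CH2Cl2, 40 °C) should give methyl 4,7-dimethyl-15-phenyl-7-[(triethylsilyl)peroxy]pentadec-4-enoate F2 as an E/Z mixture. Bu4NF in THF at 0 °C should free methyl 7-hydroperoxy-4,7-dimethyl-15-phenylpentadec-4-enoate F3. Cycloperoxymercuration with Hg(OAc)2 in CH2Cl2 (Markovnikov attack of the hydroperoxide on the trisubstituted alkene) should give methyl 3-[4-(acetoxymercurio)-3,6-dimethyl-6-(8-phenyloctyl)-1,2-dioxan-3-yl]propanoate F4. NaBH4/NaOH should then replace mercury by hydrogen and give methyl 3-[3,6-dimethyl-6-(8-phenyloctyl)-1,2-dioxan-3-yl]propanoate F5 as a mixture of stereoisomers. This sequence is not stereocontrolled: the trans racemate would be separated from the cis on silica and resolved on a chiral stationary phase, and the route is rejoined at 17.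

Step 2. The primary ozonide may fragment toward formaldehyde oxide and the ketone instead of the ketone oxide, and the hydroperoxy ketal may lose methanol or hydrogen peroxide on work-up. The fallback sets out from 3. Ozonolysis with reductive work-up (O3, CH2Cl2, −78 °C; Me2S) gives, whatever the sense of fragmentation, 10-phenyldecan-2-one F6. Ketalisation (HC(OMe)3, MeOH, TsOH) gives 2,2-dimethoxy-10-phenyldecane F7. Elimination (Me3SiOTf, iPr2NEt, CH2Cl2) gives 2-methoxy-10-phenyldec-1-ene F8, whose internal enol ether isomers converge in the next reaction. Isayama–Mukaiyama peroxidation (Co(acac)2, O2, Et3SiH, ClCH2CH2Cl, rt) then gives 7 directly, so that 6 and step 3 are bypassed.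

Step 5. Cyclopropanation may stop short of completion, and alkene 12 is hard to separate from 13; as the far better nucleophile it would divert step 6 to the known [3+2] annulation. The fallback builds the ring before the chain and sets out from 8. Hydroxyl-directed Simmons–Smith cyclopropanation (Et2Zn, CH2I2, CH2Cl2, 0 °C), which is fast and complete on the allylic alcohol, gives (1-methylcyclopropyl)methanol F9. Swern oxidation ((COCl)2, DMSO, Et3N, −78 °C) gives 1-methylcyclopropane-1-carbaldehyde F10. Wittig olefination with methyl (triphenylphosphoranylidene)acetate gives methyl (E)-3-(1-methylcyclopropyl)prop-2-enoate F11. Conjugate reduction with [(Ph3P)CuH]6 (polar hydride delivery to the β-carbon, no cyclopropylcarbinyl radical) returns to 13 free of alkene 12.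

Further compounds
F1 | step 6 | triethyl[(4-methyl-12-phenyldodec-1-en-4-yl)peroxy]silane (racemic) | CC[Si](CC)(CC)OOC(C)(CC=C)CCCCCCCCc1ccccc1
F2 | step 6 | methyl 4,7-dimethyl-15-phenyl-7-[(triethylsilyl)peroxy]pentadec-4-enoate (racemic, E/Z mixture) | CC[Si](CC)(CC)OOC(C)(CC=C(C)CCC(=O)OC)CCCCCCCCc1ccccc1
F3 | step 6 | methyl 7-hydroperoxy-4,7-dimethyl-15-phenylpentadec-4-enoate (racemic, E/Z mixture) | COC(=O)CCC(C)=CCC(C)(OO)CCCCCCCCc1ccccc1
F4 | step 6 | methyl 3-[4-(acetoxymercurio)-3,6-dimethyl-6-(8-phenyloctyl)-1,2-dioxan-3-yl]propanoate (stereoisomer mixture) | COC(=O)CCC1(C)OOC(C)(CCCCCCCCc2ccccc2)CC1[Hg]OC(C)=O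
F5 | step 6 | methyl 3-[3,6-dimethyl-6-(8-phenyloctyl)-1,2-dioxan-3-yl]propanoate (mixture of stereoisomers) | CC1(CCCCCCCCc2ccccc2)CCC(C)(CCC(=O)OC)OO1
F6 | step 2 | 10-phenyldecan-2-one | CC(=O)CCCCCCCCc1ccccc1
F7 | step 2 | 2,2-dimethoxy-10-phenyldecane | COC(C)(OC)CCCCCCCCc1ccccc1
F8 | step 2 | 2-methoxy-10-phenyldec-1-ene | COC(=C)CCCCCCCCc1ccccc1
F9 | step 5 | (1-methylcyclopropyl)methanol | CC1(CO)CC1
F10 | step 5 | 1-methylcyclopropane-1-carbaldehyde | CC1(C=O)CC1
F11 | step 5 | methyl (E)-3-(1-methylcyclopropyl)prop-2-enoate | COC(=O)/C=C/C1(C)CC1
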